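**Remark on the chemistry:** target 23 is achiral. Diene 17 is taken as the mixture of ketene acetal geometric isomers that silylation gives, since both converge on the same arene.

## Analysis of the target

Betaethrin A (23) is an achiral diaryl ether: two benzene rings joined through one oxygen, with no stereocentre and no further ring. Ring A is a methyl salicylate in which C1 carries CO2Me, C2 the chelated hydroxyl, C4 a methyl group and C6 the bridging oxygen, so the ester is flanked by oxygen on both sides. Ring B carries the ether oxygen at C1', a free phenol at C2', a methoxy group at C4' and an acetoxymethyl group at C6'. The sensitive groups are the benzylic acetate (hydrogenolysis, solvolysis, acyl transfer to a phenoxide) and the electron-rich ring B (oxidation, Friedel-Crafts alkylation). The two O-methyl groups must stay while two phenols end up free, so a late unselective demethylation is not tolerable. The difficulty is the C6-O-C1' bond: it has three ortho substituents (the ester on ring A, the oxygen at C2' and the CH2 group at C6' on ring B), and neither ring is a good SNAr electrophile. The strategy rests on the fact that C2 to C5 of ring A (OH, H, CH3, H) are the carbon skeleton of the dienolate of a 3-methylbut-2-enoate, while C6(OAr)-C1(CO2Me) is an aryloxy-substituted propiolate. The crowded ether oxygen can therefore be attached to a two-carbon unit before ring A exists, and ring A can be built around it.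

## Retrosynthetic reasoning

**23 to 22.** The last bond cut is the benzyl-oxygen bond at C2' of ring B. A benzyl ether is the one phenol protecting group that survives peracid, hydride, an alkyllithium and prolonged heating. It can be removed at the end by a Lewis acid under non-reducing conditions, which the benzylic acetate requires.

**22 to 21 to 20.** The acetyl C-O bond and then the silicon-oxygen bond at the C6' CH2 group are cut. The acetate cannot be carried through the organolithium step, so the primary alcohol travels as a silyl ether. In the forward direction, the only competing hydroxyl in 21 is the C2 phenol, which is tied up in a hydrogen bond to the ester.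

**20 to 14 + 17.** Ring A is opened at C1-C2 and C5-C6. Cutting here, and not at the C6-O bond, avoids any coupling at a tri-ortho-substituted ether position. It also maps the substitution pattern of ring A onto two open-chain partners: the 1-methoxy-1-silyloxy diene 17 supplies C2 to C5, and the aryloxypropiolate 14 supplies C6 and C1 with the ester. The forward reaction has to form two C-C bonds with the regiochemistry that places the ester between the new hydroxyl and the aryloxy group, and it has to aromatise by expelling the methoxy group of the ketal as the alcohol.

**17 to 15.** The diene is the O-silylated extended enolate of the unsaturated ester 15, one step from a bulk chemical.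

**14 to 10 + 11, and 10 to 7 + 8.** The ester carbon is cut from the alkyne, leaving the aryloxyacetylide 13, which is acylated by 11. The acetylide comes from the dichlorovinyl ether 10 by elimination and halogen-metal exchange. 10 is cut at the vinyl C-O bond to the phenol 7 and the C2 unit 8. The future diaryl ether oxygen thus forms its second C-O bond by addition to an sp carbon, where the two ortho groups of ring B do little harm.

**7 to 6 to 5 to 4.** The silyl ether is removed, the alcohol is taken back to the aldehyde, and the formyl carbon is cut from C6'. Phenol 4 has one free ortho position and a blocked para position, so a phenoxide-directed ortho-formylation can give only one isomer.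

**4 to 2 to 1.** The C1' oxygen of 4 is traced back to a formyl group by an aryl migration (Baeyer-Villiger type), and the benzyl group is removed. Aldehyde 1 already holds the oxygen pattern of ring B (future C2' oxygen ortho and methoxy para to the carbon that becomes C1').

## Alternatives that were turned down

**Alternative 1:** The C6-O bond and the C1-carboxyl bond are cut together, leading back to the phenoxide of 7, an aryne and a one-carbon electrophile.
- Forward key step: CsF would release the aryne from 3-methoxy-5-methyl-2-(trimethylsilyl)phenyl trifluoromethanesulfonate A1. The phenoxide would add at the aryne carbon meta to methoxy, and the aryl anion would be trapped by carboxylation to give the acid A2, 2-{2-(benzyloxy)-6-[(tert-butyldimethylsilyloxy)methyl]-4-methoxyphenoxy}-6-methoxy-4-methylbenzoic acid.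
- For it: it is the most convergent plan. The regiochemistry of additions to 3-alkoxyarynes is well understood, and the aryne is indifferent to crowding on the electrophile side. On these points it is stronger than the chosen route.
- Against it: no ring is formed, and ring A arrives in A2 with its C2 oxygen methylated and its carboxyl free. A hindered acid must then be esterified, and one of two aryl methyl ethers must be cleaved selectively. Fluoride is used in the presence of a silyl ether. Protonation of the aryl anion competes with carboxylation and would give an ether lacking C1. A1 itself needs several steps.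
- Comparison: the chosen route delivers the chelated hydroxyl and the methyl ester of ring A directly in their final state, with no fluoride near the silyl ether and no demethylation.

**Alternative 2:** Ring A is taken as a ready-made salicylate and ring B is built last by cutting C2'-C3', C4'-C5' and C1'-C2'.
- Forward key step: photolysis of the diazo enone A3, methyl 2-{[2-{[(tert-butyldimethylsilyl)oxy]methyl}-4-diazo-3-oxobut-1-en-1-yl]oxy}-6-hydroxy-4-methylbenzoate, would give a vinylketene by Wolff rearrangement. This would add methoxyacetylene A4 in a [2+2] sense, and the cyclobutenone would open (4π) and reclose (6π) to the phenol A5, methyl 2-{2-[(tert-butyldimethylsilyloxy)methyl]-6-hydroxy-4-methoxyphenoxy}-6-hydroxy-4-methylbenzoate.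
- For it: the benzannulation fixes the ring B pattern by mechanism and delivers the C2' hydroxyl of A5 free. No benzyl group and no debenzylation are needed, which is an advantage over the chosen route.
- Against it: A3 is a vinylogous aryl ester carrying a diazo ketone, and the salicylate oxygen is a good leaving group by addition-elimination. A3 needs a long preparation (O-alkenylation of a ring A phenol, then diazo ketone formation). A4 is volatile and unstable. The photolysis is run on a substrate with a second absorbing salicylate chromophore.
- Comparison: the chosen route reaches both of its partners by classical reactions and concentrates its risk in one thermal step.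

**Alternative 3:** Ring A is cut at C1-C6 and C4-C5.
- Forward key step: the electron-poor pyrone A6, methyl 4-methoxy-6-methyl-2-oxo-2H-pyran-3-carboxylate, would react as the diene across its C3 and C6 with the ethynyl ether A7, 1-(benzyloxy)-3-{[(tert-butyldimethylsilyl)oxy]methyl}-2-(ethynyloxy)-5-methoxybenzene, which is available from 10 by the same elimination with a proton quench. The bridged lactone would decarboxylate to A8, methyl 2-{2-(benzyloxy)-6-[(tert-butyldimethylsilyloxy)methyl]-4-methoxyphenoxy}-6-methoxy-4-methylbenzoate.
- For it: it shares the ring B chemistry of the chosen route. The polarities of the electron-rich alkyne A7 and the electron-poor pyrone A6 match, and the decarboxylation makes aromatisation irreversible and clean. On that last point it is at least as good as the loss of alcohol in the chosen route.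
- Against it: the 4-methoxy group lowers the reactivity of A6 as an inverse-demand diene. Pyrone cycloadditions usually need temperatures at which a terminal aryl ynol ether such as A7 tends to oligomerise. A6 needs its own multistep synthesis. The C2 oxygen of A8 arrives methylated, so the final Lewis acid step would have to distinguish two aryl methyl ethers by chelation alone.
- Comparison: the chosen route uses a diene that is one step from a bulk ester, is more nucleophilic at its reacting terminus, and gives the free chelated hydroxyl without any ether cleavage on ring A.

Key step: step 9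

## Route

Step 1
Reactants: 1 2-hydroxy-4-methoxybenzaldehyde
Product: 2 2-(benzyloxy)-4-methoxybenzaldehyde
Conditions: BnBr, K2CO3, DMF, 60 °C
Reagents that add atoms: benzyl bromide, BrCc1ccccc1
Why: Williamson etherification of the only acidic hydroxyl; the benzyl ether is chosen because it withstands peracid, hydride, butyllithium and heat and can later be removed by BCl3 without hydrogen.

Step 2
Reactants: 2 2-(benzyloxy)-4-methoxybenzaldehyde
Product: 4 2-(benzyloxy)-4-methoxyphenol, via aryl formate 3 (not isolated)
Conditions: mCPBA, CH2Cl2, 0 °C to rt; then KOH, MeOH/H2O, 0 °C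
Reagents that add atoms: 3-chloroperoxybenzoic acid (mCPBA), OOC(=O)c1cccc(Cl)c1
Why: Baeyer-Villiger (Dakin-type) oxidation; the aryl group migrates in the Criegee intermediate because the ring carries ortho and para alkoxy donors, and the formate 3 is saponified in the same flask. This places the future ether oxygen para to the methoxy group and ortho to the benzyloxy group.

Step 3
Reactants: 4 2-(benzyloxy)-4-methoxyphenol
Product: 5 3-(benzyloxy)-2-hydroxy-5-methoxybenzaldehyde
Conditions: (CH2O)n, MgCl2, Et3N, MeCN, reflux
Reagents that add atoms: paraformaldehyde (as formaldehyde), C=O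
Why: Magnesium-mediated ortho-formylation (Casnati-Skattebøl type): the magnesium phenoxide delivers formaldehyde to the only free ortho position and the benzylic alkoxide is oxidised by a second formaldehyde through hydride transfer. The para position is blocked by methoxy, so one regioisomer is expected.

Step 4
Reactants: 5 3-(benzyloxy)-2-hydroxy-5-methoxybenzaldehyde
Product: 6 2-(benzyloxy)-6-(hydroxymethyl)-4-methoxyphenol
Conditions: NaBH4, MeOH/THF, 0 °C; aq. NH4Cl work-up
Reagents that add atoms: none
Why: Borohydride reduction of an aryl aldehyde; the neutral work-up avoids ionisation of the salicyl alcohol to an ortho-quinone methide.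

Step 5
Reactants: 6 2-(benzyloxy)-6-(hydroxymethyl)-4-methoxyphenol
Product: 7 2-(benzyloxy)-6-{[(tert-butyldimethylsilyl)oxy]methyl}-4-methoxyphenol
Conditions: TBSCl (1.05 equiv), imidazole, CH2Cl2, 0 °C
Reagents that add atoms: tert-butyldimethylsilyl chloride, CC(C)(C)[Si](C)(C)Cl
Why: Selective silylation of the primary alcohol; the phenol is flanked by two ortho substituents and reacts more slowly with the bulky silyl chloride. Any bis-silyl ether can be returned to 7 by K2CO3 in MeOH, which cleaves only the aryl silyl ether.

Step 6
Reactants: 7 2-(benzyloxy)-6-{[(tert-butyldimethylsilyl)oxy]methyl}-4-methoxyphenol, 8 trichloroethylene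
Product: 10 1-(benzyloxy)-3-{[(tert-butyldimethylsilyl)oxy]methyl}-2-{[(E)-1,2-dichloroethenyl]oxy}-5-methoxybenzene, via dichloroacetylene 9 (not isolated)
Conditions: K2CO3, DMF, 70 °C
Reagents that add atoms: none
Why: Base-induced dehydrochlorination of 8 gives dichloroacetylene in solution, and the phenoxide adds anti across it to give the (E)-1,2-dichlorovinyl ether, a known preparation of aryl dichlorovinyl ethers. The C-O bond forms at an sp carbon, so the two ortho groups of ring B interfere little; 9 is generated and consumed in solution only.

Step 7
Reactants: 10 1-(benzyloxy)-3-{[(tert-butyldimethylsilyl)oxy]methyl}-2-{[(E)-1,2-dichloroethenyl]oxy}-5-methoxybenzene, 11 methyl chloroformate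
Product: 14 methyl 3-{2-(benzyloxy)-6-[(tert-butyldimethylsilyloxy)methyl]-4-methoxyphenoxy}prop-2-ynoate, via chloroalkyne 12 (not isolated), via lithium acetylide 13 (not isolated)
Conditions: n-BuLi (2.2 equiv), THF, -78 to -40 °C; then cannulation into ClCO2Me (3 equiv), THF, -78 to 0 °C; pH 7 buffer; rapid filtration through Et3N-deactivated silica
Reagents that add atoms: none
Why: Dehydrochlorination gives the chloroalkyne, chlorine-lithium exchange gives the aryloxyacetylide, and this is C-acylated by the chloroformate (acetylide acylation). Inverse addition into excess chloroformate keeps 13 away from product 14, and at -78 °C vinylic deprotonation is much faster than metalation of the benzyl ether or the arene.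

Step 8
Reactants: 15 methyl 3-methylbut-2-enoate
Product: 17 1-methoxy-3-methyl-1-(trimethylsilyloxy)buta-1,3-diene, via lithium dienolate 16 (not isolated)
Conditions: LiN(iPr)2, THF, -78 °C; Me3SiCl, -78 °C to rt; filtration from pentane, distillation
Reagents that add atoms: chlorotrimethylsilane, C[Si](C)(C)Cl
Why: Kinetic γ-deprotonation of the senecioate gives the extended enolate, which is silylated on oxygen (formation of a vinylketene silyl acetal), a known preparation of this diene.

Step 9
Reactants: 14 methyl 3-{2-(benzyloxy)-6-[(tert-butyldimethylsilyloxy)methyl]-4-methoxyphenoxy}prop-2-ynoate, 17 1-methoxy-3-methyl-1-(trimethylsilyloxy)buta-1,3-diene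
Product: 20 methyl 2-{2-(benzyloxy)-6-[(tert-butyldimethylsilyloxy)methyl]-4-methoxyphenoxy}-6-hydroxy-4-methylbenzoate, via cycloadduct 18 (not isolated), via aryl trimethylsilyl ether 19 (not isolated)
Conditions: 17 (3 equiv), toluene, 110 °C, sealed tube; then K2CO3 (cat.), MeOH, rt
Reagents that add atoms: none
Why: Proposed new method: the dienophile is a push-pull alkyne whose aryloxy-bearing carbon is both the β-position of the ynoate and the oxocarbenium-like carbon of the ynol ether, so the CH2 terminus of 17, which carries the largest HOMO coefficient, should bond there first (C5-C6) and the acetal carbon should then close onto the ester-bearing carbon (C1-C2), either in one asynchronous [4+2] event or through a silyloxocarbenium/allenoate zwitterion. The closest known reaction type is the Diels-Alder reaction of 1-alkoxy-1-silyloxybuta-1,3-dienes with propiolates and acetylenedicarboxylates, which gives salicylates after loss of the alcohol; a 3-aryloxypropiolate has not been used as the 2π partner. Ring A is closed as a six-membered carbocycle by intermolecular [4+2] cycloaddition, and in the stepwise limit the second bond forms by 6-(enolexo)-exo-trig attack of the allenoate α-carbon on the silyloxocarbenium carbon. Cycloadduct 18 holds one ketal stereocentre that forms as a racemate and vanishes on aromatisation, so no stereocontrol is needed, and both geometric isomers of 17 give the same product. The selectivity that matters is regiochemical: the ester must end between the new hydroxyl and the aryloxy group, and this is secured because the donor terminus of the diene and the acceptor carbon of 14 are polarised in the matching sense by the three oxygen substituents and the ester. Aromatisation can only expel methanol from the ketal carbon together with a hydrogen from C5, since the aryloxy group sits on an sp2 carbon and cannot leave, and methanolysis with K2CO3 then cleaves the aryl trimethylsilyl ether 19 while the primary silyl ether stays. Heat without a Lewis acid is chosen because a Lewis acid would hydrate or ionise the ynol ether and favour an open-chain Mukaiyama-Michael product.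

Step 10
Reactants: 20 methyl 2-{2-(benzyloxy)-6-[(tert-butyldimethylsilyloxy)methyl]-4-methoxyphenoxy}-6-hydroxy-4-methylbenzoate
Product: 21 methyl 2-[2-(benzyloxy)-6-(hydroxymethyl)-4-methoxyphenoxy]-6-hydroxy-4-methylbenzoate
Conditions: Bu4NF, AcOH, THF, 0 °C to rt
Reagents that add atoms: none
Why: Fluoride desilylation of a primary silyl ether; buffering with acetic acid keeps the salicylate phenol protonated and the ester untouched.

Step 11
Reactants: 21 methyl 2-[2-(benzyloxy)-6-(hydroxymethyl)-4-methoxyphenoxy]-6-hydroxy-4-methylbenzoate
Product: 22 methyl 2-[2-(acetoxymethyl)-6-(benzyloxy)-4-methoxyphenoxy]-6-hydroxy-4-methylbenzoate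
Conditions: Ac2O (1.2 equiv), pyridine, CH2Cl2, 0 °C
Reagents that add atoms: acetic anhydride, CC(=O)OC(C)=O
Why: Selective O-acetylation of the primary alcohol; the only other hydroxyl is the C2 phenol, which is hydrogen-bonded to the ester and acylates much more slowly without an acyl-transfer catalyst.

Step 12
Reactants: 22 methyl 2-[2-(acetoxymethyl)-6-(benzyloxy)-4-methoxyphenoxy]-6-hydroxy-4-methylbenzoate
Product: 23 Betaethrin A, methyl 2-[2-(acetoxymethyl)-6-hydroxy-4-methoxyphenoxy]-6-hydroxy-4-methylbenzoate
Conditions: BCl3, C6HMe5, CH2Cl2, -78 °C; then MeOH, aq. NaHCO3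
Reagents that add atoms: none
Why: Lewis acid debenzylation with a cation scavenger: boron binds the benzyl ether oxygen, and the benzyl cation is captured by pentamethylbenzene and not by ring B. No hydrogen is used, so the benzylic acetate is not hydrogenolysed, and at -78 °C the unchelated aryl methyl ether and the methyl ester should be left alone.

## Compound list

1 | 2-hydroxy-4-methoxybenzaldehyde | COc1ccc(C=O)c(O)c1 | starting material
2 | 2-(benzyloxy)-4-methoxybenzaldehyde | COc1ccc(C=O)c(OCc2ccccc2)c1 | intermediate
3 | 2-(benzyloxy)-4-methoxyphenyl formate | COc1ccc(OC=O)c(OCc2ccccc2)c1 | intermediate (not isolated)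
4 | 2-(benzyloxy)-4-methoxyphenol | COc1ccc(O)c(OCc2ccccc2)c1 | intermediate
5 | 3-(benzyloxy)-2-hydroxy-5-methoxybenzaldehyde | COc1cc(C=O)c(O)c(OCc2ccccc2)c1 | intermediate
6 | 2-(benzyloxy)-6-(hydroxymethyl)-4-methoxyphenol | COc1cc(CO)c(O)c(OCc2ccccc2)c1 | intermediate
7 | 2-(benzyloxy)-6-{[(tert-butyldimethylsilyl)oxy]methyl}-4-methoxyphenol | COc1cc(CO[Si](C)(C)C(C)(C)C)c(O)c(OCc2ccccc2)c1 | intermediate
8 | trichloroethylene | ClC=C(Cl)Cl | starting material
9 | dichloroacetylene | ClC#CCl | intermediate (not isolated)
10 | 1-(benzyloxy)-3-{[(tert-butyldimethylsilyl)oxy]methyl}-2-{[(E)-1,2-dichloroethenyl]oxy}-5-methoxybenzene | COc1cc(CO[Si](C)(C)C(C)(C)C)c(O/C(Cl)=C\Cl)c(OCc2ccccc2)c1 | intermediate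
11 | methyl chloroformate | COC(=O)Cl | starting material
12 | 1-(benzyloxy)-3-{[(tert-butyldimethylsilyl)oxy]methyl}-2-[(chloroethynyl)oxy]-5-methoxybenzene | COc1cc(CO[Si](C)(C)C(C)(C)C)c(OC#CCl)c(OCc2ccccc2)c1 | intermediate (not isolated)
13 | lithium 2-{2-(benzyloxy)-6-[(tert-butyldimethylsilyloxy)methyl]-4-methoxyphenoxy}ethyn-1-ide | COc1cc(CO[Si](C)(C)C(C)(C)C)c(OC#C[Li])c(OCc2ccccc2)c1 | intermediate (not isolated)
14 | methyl 3-{2-(benzyloxy)-6-[(tert-butyldimethylsilyloxy)methyl]-4-methoxyphenoxy}prop-2-ynoate | COC(=O)C#COc1c(OCc2ccccc2)cc(OC)cc1CO[Si](C)(C)C(C)(C)C | intermediate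
15 | methyl 3-methylbut-2-enoate | COC(=O)C=C(C)C | starting material
16 | lithium 1-methoxy-3-methylbuta-1,3-dien-1-olate | [Li]OC(OC)=CC(C)=C | intermediate (not isolated)
17 | 1-methoxy-3-methyl-1-(trimethylsilyloxy)buta-1,3-diene (mixture of ketene acetal isomers) | COC(O[Si](C)(C)C)=CC(C)=C | intermediate
18 | methyl 2-{2-(benzyloxy)-6-[(tert-butyldimethylsilyloxy)methyl]-4-methoxyphenoxy}-6-methoxy-4-methyl-6-(trimethylsilyloxy)cyclohexa-1,4-diene-1-carboxylate (racemic) | COC(=O)C1=C(Oc2c(OCc3ccccc3)cc(OC)cc2CO[Si](C)(C)C(C)(C)C)CC(C)=CC1(OC)O[Si](C)(C)C | intermediate (not isolated)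
19 | methyl 2-{2-(benzyloxy)-6-[(tert-butyldimethylsilyloxy)methyl]-4-methoxyphenoxy}-4-methyl-6-(trimethylsilyloxy)benzoate | COC(=O)c1c(O[Si](C)(C)C)cc(C)cc1Oc1c(OCc2ccccc2)cc(OC)cc1CO[Si](C)(C)C(C)(C)C | intermediate (not isolated)
20 | methyl 2-{2-(benzyloxy)-6-[(tert-butyldimethylsilyloxy)methyl]-4-methoxyphenoxy}-6-hydroxy-4-methylbenzoate | COC(=O)c1c(O)cc(C)cc1Oc1c(OCc2ccccc2)cc(OC)cc1CO[Si](C)(C)C(C)(C)C | intermediate
21 | methyl 2-[2-(benzyloxy)-6-(hydroxymethyl)-4-methoxyphenoxy]-6-hydroxy-4-methylbenzoate | COC(=O)c1c(O)cc(C)cc1Oc1c(OCc2ccccc2)cc(OC)cc1CO | intermediate
22 | methyl 2-[2-(acetoxymethyl)-6-(benzyloxy)-4-methoxyphenoxy]-6-hydroxy-4-methylbenzoate | COC(=O)c1c(O)cc(C)cc1Oc1c(OCc2ccccc2)cc(OC)cc1COC(C)=O | intermediate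
23 | Betaethrin A, methyl 2-[2-(acetoxymethyl)-6-hydroxy-4-methoxyphenoxy]-6-hydroxy-4-methylbenzoate | COC(=O)c1c(O)cc(C)cc1Oc1c(O)cc(OC)cc1COC(C)=O | target

## Step count and least certain steps

Total step count: 12. Longest linear sequence: 11 steps (steps 1 to 7 and 9 to 12); step 8 is a one-step side branch.

**Step 9 (key step, proposed new method).**
- What may go wrong: the cycloaddition may fail to start at a temperature both partners tolerate, because the aryloxy donor raises the LUMO of the ynoate. Thermal silyl migration in the diene and hydration or oligomerisation of the ynol ether would then take over. The reaction may also stop after the first C-C bond at an open-chain vinylogous Michael adduct.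
- Fallback (known chemistry, ether bond by copper catalysis): it sets out from phenol 7 and comes back to the route at 21. Commercial 3-bromo-5-methylphenol F1 would be protected with chloromethyl methyl ether and iPr2NEt to give 1-bromo-3-(methoxymethoxy)-5-methylbenzene F2. F2 would be lithiated between bromine and the acetal oxygen with LiN(iPr)2 at -78 °C and trapped with methyl chloroformate 11 to give methyl 2-bromo-6-(methoxymethoxy)-4-methylbenzoate F3. Ligand-accelerated Ullmann ether synthesis of 7 with F3 (CuI, picolinic acid, K3PO4, DMSO, 90 °C) would use the ortho ester to assist copper insertion and give methyl 2-{2-(benzyloxy)-6-[(tert-butyldimethylsilyloxy)methyl]-4-methoxyphenoxy}-6-(methoxymethoxy)-4-methylbenzoate F4. Dilute HCl in MeOH would then remove the acetal and the silyl ether of F4 together and give 21, so that F1 is four steps from the main route.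

**Step 7.**
- What may go wrong: acetylide 13 may attack the newly formed ynoate 14 (conjugate addition or ketone formation). The alkyllithium may metalate a benzylic position. The push-pull alkyne may hydrate during isolation.
- Fallback: it sets out from 10 and comes back to the route at 14. Acetylide 13 would be generated as before and quenched with carbon dioxide, giving lithium 3-{2-(benzyloxy)-6-[(tert-butyldimethylsilyloxy)methyl]-4-methoxyphenoxy}prop-2-ynoate F5. The carboxylate F5 cannot react further with 13, and it would be O-methylated without isolation of the free acid (MeI, DMF) to give 14.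

**Step 12.**
- What may go wrong: the Lewis acid may ionise or cleave the benzylic acetate, and Friedel-Crafts benzylation of the electron-rich ring B may compete with capture by the scavenger.
- Fallback: it sets out from 21 and comes back to the route at 23, and it reverses the order of events. Hydrogenolysis of the benzyl ether (H2 over Pd/C, palladium metal on carbon, EtOAc) before any acetate is present would give methyl 2-hydroxy-6-[2-hydroxy-6-(hydroxymethyl)-4-methoxyphenoxy]-4-methylbenzoate F6. Candida antarctica lipase B with vinyl acetate would then acetylate the primary alcohol of F6 and leave both phenols free, giving 23.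

**Step 3.**
- What may go wrong: conversion may be incomplete because the neighbouring benzyloxy group chelates magnesium, and prolonged heating may lead to over-reaction to methoxymethylated or diarylmethane by-products.
- Fallback: it sets out from 4 and comes back to the route at 6, so step 4 is skipped. Phenylboronic acid and paraformaldehyde (cat. propionic acid, toluene, reflux with water removal) would deliver the one-carbon unit to the ortho position inside a boronate template and give 8-(benzyloxy)-6-methoxy-2-phenyl-4H-1,3,2-benzodioxaborine F7. Transesterification of F7 with propane-1,3-diol would release 6.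

## Further compounds

F1 | step 9 | 3-bromo-5-methylphenol | Cc1cc(O)cc(Br)c1
F2 | step 9 | 1-bromo-3-(methoxymethoxy)-5-methylbenzene | COCOc1cc(C)cc(Br)c1
F3 | step 9 | methyl 2-bromo-6-(methoxymethoxy)-4-methylbenzoate | COCOc1cc(C)cc(Br)c1C(=O)OC
F4 | step 9 | methyl 2-{2-(benzyloxy)-6-[(tert-butyldimethylsilyloxy)methyl]-4-methoxyphenoxy}-6-(methoxymethoxy)-4-methylbenzoate | COCOc1cc(C)cc(Oc2c(OCc3ccccc3)cc(OC)cc2CO[Si](C)(C)C(C)(C)C)c1C(=O)OC
F5 | step 7 | lithium 3-{2-(benzyloxy)-6-[(tert-butyldimethylsilyloxy)methyl]-4-methoxyphenoxy}prop-2-ynoate | [Li+].[O-]C(=O)C#COc1c(OCc2ccccc2)cc(OC)cc1CO[Si](C)(C)C(C)(C)C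
F6 | step 12 | methyl 2-hydroxy-6-[2-hydroxy-6-(hydroxymethyl)-4-methoxyphenoxy]-4-methylbenzoate | COC(=O)c1c(O)cc(C)cc1Oc1c(O)cc(OC)cc1CO
F7 | step 3 | 8-(benzyloxy)-6-methoxy-2-phenyl-4H-1,3,2-benzodioxaborine | COc1cc2c(c(OCc3ccccc3)c1)OB(c1ccccc1)OC2
A1 | alternative 1 | 3-methoxy-5-methyl-2-(trimethylsilyl)phenyl trifluoromethanesulfonate | COc1cc(C)cc(OS(=O)(=O)C(F)(F)F)c1[Si](C)(C)C
A2 | alternative 1 | 2-{2-(benzyloxy)-6-[(tert-butyldimethylsilyloxy)methyl]-4-methoxyphenoxy}-6-methoxy-4-methylbenzoic acid | COc1cc(C)cc(Oc2c(OCc3ccccc3)cc(OC)cc2CO[Si](C)(C)C(C)(C)C)c1C(=O)O
A3 | alternative 2 | methyl 2-{[2-{[(tert-butyldimethylsilyl)oxy]methyl}-4-diazo-3-oxobut-1-en-1-yl]oxy}-6-hydroxy-4-methylbenzoate (alkene geometry left open) | COC(=O)c1c(O)cc(C)cc1OC=C(CO[Si](C)(C)C(C)(C)C)C(=O)C=[N+]=[N-]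
A4 | alternative 2 | methoxyacetylene | COC#C
A5 | alternative 2 | methyl 2-{2-[(tert-butyldimethylsilyloxy)methyl]-6-hydroxy-4-methoxyphenoxy}-6-hydroxy-4-methylbenzoate | COC(=O)c1c(O)cc(C)cc1Oc1c(O)cc(OC)cc1CO[Si](C)(C)C(C)(C)C
A6 | alternative 3 | methyl 4-methoxy-6-methyl-2-oxo-2H-pyran-3-carboxylate | COC(=O)C1=C(OC)C=C(C)OC1=O
A7 | alternative 3 | 1-(benzyloxy)-3-{[(tert-butyldimethylsilyl)oxy]methyl}-2-(ethynyloxy)-5-methoxybenzene | C#COc1c(OCc2ccccc2)cc(OC)cc1CO[Si](C)(C)C(C)(C)C
A8 | alternative 3 | methyl 2-{2-(benzyloxy)-6-[(tert-butyldimethylsilyloxy)methyl]-4-methoxyphenoxy}-6-methoxy-4-methylbenzoate | COC(=O)c1c(OC)cc(C)cc1Oc1c(OCc2ccccc2)cc(OC)cc1CO[Si](C)(C)C(C)(C)C
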